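The aromatic ring is assembled from acyclic pieces. The C17 chain is attached at ring carbon C5 and the hydroxyls at C1 and C3 are both meta to it, the substitution pattern of a 5-alkylcyclohexane-1,3-dione. The ring is therefore cut at C5–C6 and C1–C2 into dimethyl malonate and an acyclic (E)-methyl enone, C21, whose (S)-carbinol lies fourteen methylenes beyond the alkene. A single methoxide-mediated Michael–Claisen annulation makes both bonds and the six-membered carbocycle with the oxygen pattern already in place; iodine-catalysed dehydrogenation and loss of the ester carbon then deliver the resorcinol. The stereocentre comes from an early catalytic asymmetric ethylation.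

Key step: step 5

Assumption: the β-dicarbonyl compound 10 is drawn as its keto tautomer although it is largely enolised, the ring stereocentres of 9 and 10 (formed without control, lost on aromatisation) are left undefined, and the (1R,2R)-ligand of step 2 is taken as the enantiomer that sends ethyl to the Si face, to be checked by Mosher-ester analysis of 4 and replaced by its antipode if needed.

Step 1
Reactants: 1 16-hexadecanolide
Product: 2 16-hydroxyhexadecanal
Conditions: i-Bu2AlH (1.1 equiv), CH2Cl2, −78 °C; MeOH, then aq. potassium sodium tartrate
Reagents that add atoms: none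
Why: Partial ester reduction with i-Bu2AlH, in which one hydride adds at −78 °C to give an aluminium hemiacetal that persists until hydrolysis, and since a 17-membered lactol has no stability the product is released as the open-chain ω-hydroxy aldehyde.

Step 2
Reactants: 2 16-hydroxyhexadecanal; 3 diethylzinc
Product: 4 (S)-octadecane-1,16-diol
Conditions: Et2Zn (3 equiv), Ti(Oi-Pr)4 (1.5 equiv), (1R,2R)-1,2-bis(trifluoromethanesulfonamido)cyclohexane (5 mol %), toluene, −20 °C; then 1 M HCl
Reagents that add atoms: diethylzinc, CC[Zn]CC
Why: Ligand-accelerated, titanium-mediated enantioselective addition of a dialkylzinc to an aldehyde, in which the chiral bis(sulfonamido)titanium complex should direct ethyl to the Si face of the unbranched aldehyde and so form the new carbinol C16 as (S), while the first equivalent of Et2Zn only converts the remote hydroxyl into an alkoxide of the same kind as the product alkoxide.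

Step 3
Reactants: 4 (S)-octadecane-1,16-diol
Product: 5 (S)-16-hydroxyoctadecanal
Conditions: TEMPO (10 mol %), PhI(OAc)2 (1.1 equiv), CH2Cl2, rt
Reagents that add atoms: none
Why: Oxoammonium (TEMPO/PhI(OAc)2) oxidation is strongly selective for an unhindered primary hydroxyl over a secondary one and stops at the aldehyde without water, so the C16 carbinol and its configuration should stay untouched.

Step 4
Reactants: 5 (S)-16-hydroxyoctadecanal; 6 1-(triphenylphosphoranylidene)propan-2-one
Product: 7 (S,E)-19-hydroxyhenicos-3-en-2-one
Conditions: Ph3P=CHC(O)CH3 (1.5 equiv), toluene, 80 °C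
Reagents that add atoms: 1-(triphenylphosphoranylidene)propan-2-one, CC(=O)C=P(c1ccccc1)(c1ccccc1)c1ccccc1
Why: Wittig olefination with a ketone-stabilised ylide, which reacts only at the aldehyde under neutral conditions, tolerates the free hydroxyl and should give the enone with the E-selectivity typical of stabilised ylides.

Step 5
Reactants: 7 (S,E)-19-hydroxyhenicos-3-en-2-one; 8 dimethyl malonate
Product: 10 methyl 6-[(S)-15-hydroxyheptadecyl]-2,4-dioxocyclohexane-1-carboxylate, via Michael adduct 9 (not isolated)
Conditions: NaOMe (1.3 equiv), dimethyl malonate (1.2 equiv), MeOH, reflux; then 1 M HCl, 0 °C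
Reagents that add atoms: dimethyl malonate, COC(=O)CC(=O)OC
Why: Methoxide forms the malonate anion, which adds to the enone β-carbon C4 (future arene C5) to give 9; proton transfer then gives the methyl ketone enolate, which acylates at a malonate ester carbonyl with loss of methoxide (Claisen/Dieckmann condensation) and closes the carbocycle. The closest known reaction type is the classical malonate Michael–Claisen route from alk-3-en-2-ones to 5-alkylcyclohexane-1,3-diones (for example dimedone from mesityl oxide). The single ring closes in a 6-(enolendo)-exo-trig mode, which is favoured. Ring carbons C6 and C1 become stereogenic without control, which does not matter because C1 is enolisable and both become sp2 on aromatisation, while C15′ of the chain is far from every reacting site. The step needs 1,4- over 1,2-addition and acylation from the methyl side: the soft, reversibly adding malonate secures the first, only the methyl enolate can reach an ester through a six-membered transition state, and final deprotonation of the cyclic β-dicarbonyl product draws all equilibria towards 10. Methanol as solvent returns any ester exchange at the C15′ alkoxide to the methyl ester.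

Step 6
Reactants: 10 methyl 6-[(S)-15-hydroxyheptadecyl]-2,4-dioxocyclohexane-1-carboxylate
Product: 11 methyl 2,4-dihydroxy-6-[(S)-15-hydroxyheptadecyl]benzoate
Conditions: I2 (20 mol %), DMSO, 80 °C; aq. Na2S2O3 work-up
Reagents that add atoms: none
Why: Iodine-catalysed oxidative aromatisation with DMSO as terminal oxidant (known for 2,4-dioxocyclohexanecarboxylates and cyclohexenones), in which the enolised β-dicarbonyl is iodinated at C1 or C3, HI is eliminated to a cyclohexadienone that tautomerises to the resorcylate and DMSO reoxidises HI to I2, while the isolated secondary carbinol is not activated towards this mild oxidant and the ester should damp iodination of the new ring.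

Step 7
Reactants: 11 methyl 2,4-dihydroxy-6-[(S)-15-hydroxyheptadecyl]benzoate
Product: 12 hansfordiol C, 5-[(S)-15-hydroxyheptadecyl]benzene-1,3-diol
Conditions: KOH, MeOH/H2O, reflux, Ar; then 2 M HCl, 80 °C
Reagents that add atoms: none
Why: Saponification followed by protodecarboxylation of a 2,4-dihydroxybenzoic acid (as in the conversion of orsellinates into orcinol), which loses CO2 readily because ipso-protonation is assisted by the ortho- and para-hydroxyls, the C15′ carbinol being inert to both the base and the dilute acid.

Compound list
1 | 16-hexadecanolide (oxacycloheptadecan-2-one) | O=C1CCCCCCCCCCCCCCCO1 | starting material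
2 | 16-hydroxyhexadecanal | O=CCCCCCCCCCCCCCCCO | intermediate
3 | diethylzinc | CC[Zn]CC | starting material
4 | (S)-octadecane-1,16-diol | CC[C@H](O)CCCCCCCCCCCCCCCO | intermediate
5 | (S)-16-hydroxyoctadecanal | CC[C@H](O)CCCCCCCCCCCCCCC=O | intermediate
6 | 1-(triphenylphosphoranylidene)propan-2-one | CC(=O)C=P(c1ccccc1)(c1ccccc1)c1ccccc1 | starting material
7 | (S,E)-19-hydroxyhenicos-3-en-2-one | CC[C@H](O)CCCCCCCCCCCCCC/C=C/C(C)=O | intermediate
8 | dimethyl malonate | COC(=O)CC(=O)OC | starting material
9 | dimethyl 2-[(19S)-19-hydroxy-2-oxohenicosan-4-yl]propanedioate (both C4 epimers, not isolated) | CC[C@H](O)CCCCCCCCCCCCCCC(CC(C)=O)C(C(=O)OC)C(=O)OC | intermediate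
10 | methyl 6-[(S)-15-hydroxyheptadecyl]-2,4-dioxocyclohexane-1-carboxylate (ring diastereomers, largely enolised) | CC[C@H](O)CCCCCCCCCCCCCCC1CC(=O)CC(=O)C1C(=O)OC | intermediate
11 | methyl 2,4-dihydroxy-6-[(S)-15-hydroxyheptadecyl]benzoate | CC[C@H](O)CCCCCCCCCCCCCCc1cc(O)cc(O)c1C(=O)OC | intermediate
12 | hansfordiol C, 5-[(S)-15-hydroxyheptadecyl]benzene-1,3-diol | CC[C@H](O)CCCCCCCCCCCCCCc1cc(O)cc(O)c1 | target

Total step count: 7
Longest linear sequence: 7 steps (1 to 12)

Steps most likely to fail

Step 6. The catalytic cycle may stall if iodine is held as an α-iodo diketone or aryl iodide, the electron-rich ring may be iodinated, or the C15′ carbinol may be oxidised. The fallback sets out from 10 and comes back at 12. Compound 10 would be saponified and decarboxylated (aq. NaOH, reflux; then HCl, heat) to 5-[(S)-15-hydroxyheptadecyl]cyclohexane-1,3-dione F1. Stoichiometric I2 in refluxing MeOH would then aromatise F1 through its methyl enol ether to (S)-17-(3,5-dimethoxyphenyl)heptadecan-3-ol F2. Both methyl ethers would be cleaved by fusion with excess MeMgI (neat, 160 °C), the carbinol being carried as its magnesium alkoxide, to give 12. Thiolate reagents are avoided here because resorcinol dimethyl ethers tend to stop at the monomethyl ether.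

Step 2. Facial selectivity may be poor, or a racemic background ethylation may be promoted by zinc or titanium alkoxide aggregates of the free ω-hydroxyl. The fallback sets out from 2 and comes back at 4. Corey–Chaykovsky epoxidation of 2 (Me3SI, NaH, DMSO/THF) would give racemic 15-(oxiran-2-yl)pentadecan-1-ol F3. Hydrolytic kinetic resolution with 0.55 equiv of water and the (salen)Co(OAc) complex of trivalent cobalt (the (R,R)-enantiomer expected) would leave (R)-15-(oxiran-2-yl)pentadecan-1-ol F4 and convert its antipode into (S)-heptadecane-1,2,17-triol F5, which is removed by chromatography. MeMgBr with catalytic CuI (THF, −30 °C) would open F4 at the terminal carbon and give 4, the carbinol centre not being touched.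

Step 1. Over-reduction to hexadecane-1,16-diol may occur if the aluminium hemiacetal of the strain-free macrolactone collapses before the quench, and stopping early leaves lactone. The fallback sets out from 1 and comes back at 2. The lactone would be opened with MeNH(OMe)·HCl and i-PrMgCl (THF, −10 °C) to the Weinreb amide 16-hydroxy-N-methoxy-N-methylhexadecanamide F6. LiAlH4 (THF, 0 °C) would reduce F6 through a chelated tetrahedral intermediate that cannot collapse before work-up and give 2.

Further compounds
F1 | step 6 | 5-[(S)-15-hydroxyheptadecyl]cyclohexane-1,3-dione | CC[C@H](O)CCCCCCCCCCCCCCC1CC(=O)CC(=O)C1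
F2 | step 6 | (S)-17-(3,5-dimethoxyphenyl)heptadecan-3-ol | CC[C@H](O)CCCCCCCCCCCCCCc1cc(OC)cc(OC)c1
F3 | step 2 | rac-15-(oxiran-2-yl)pentadecan-1-ol | OCCCCCCCCCCCCCCCC1CO1
F4 | step 2 | (R)-15-(oxiran-2-yl)pentadecan-1-ol | OCCCCCCCCCCCCCCC[C@@H]1CO1
F5 | step 2 | (S)-heptadecane-1,2,17-triol | OCCCCCCCCCCCCCCC[C@H](O)CO
F6 | step 1 | 16-hydroxy-N-methoxy-N-methylhexadecanamide | CON(C)C(=O)CCCCCCCCCCCCCCCO
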